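The data stem from a simulated flask with made-up constants, noise included.

- At 40 min, the flask asked about is Monday's run carried on past its last reading at 15.0 min. In the suspected steps, each substrate takes one partner to reach its product, and the free catalyst comes back unchanged.

common to all: left-handed substrate 0.50 mM; right-handed substrate 0.50 mM; free catalyst 0.43 µM
- Monday's: partner 1.5 mM; racemization catalyst 0.31 µM; the very flask that is asked about, followed so far
- Tuesday's: partner 1.5 mM; racemization catalyst 0.46 µM; run made earlier
- flask: partner 1.50 mM; racemization catalyst 0.31 µM; time 40 min

| run | time / min | left-handed product / % | right-handed product / % |
|---|---|---|---|
| Monday's | 2.50 | 46.4 | 33.0 |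
| Monday's | 5.00 | 51.0 | 42.8 |
| Monday's | 8.00 | 50.6 | 47.0 |
| Monday's | 10.0 | 51.8 | 46.5 |
| Monday's | 12.0 | 51.6 | 46.7 |
| Monday's | 15.0 | 52.0 | 48.5 |
| Tuesday's | 1.00 | 35.9 | 20.6 |
| Tuesday's | 3.00 | 49.0 | 35.3 |
| Tuesday's | 6.00 | 51.3 | 42.4 |
| Tuesday's | 8.00 | 51.9 | 44.7 |
| Tuesday's | 12.0 | 51.1 | 47.5 |
| Tuesday's | 15.0 | 51.3 | 49.6 |

(each reading ± 1 percentage point)

- why nothing more happens at 40 min, or that something still does (forward and back rates have come level / it is still moving / no working catalyst is left / the partner has run out first / all of the left-handed substrate has reacted)
- left-handed product at 40 min, in percent of the left-handed substrate and right-handed substrate together charged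
- right-handed product at 40 min, in percent of the left-handed substrate and right-handed substrate together charged

- free catalyst is single-handed; left-handed substrate and right-handed substrate are mirror images of each other, charged as a racemate, each of them at the stated concentration
- the numbers in the tables scatter with a standard deviation of 1 percentage point
- on the list of suspects stand: partner + free catalyst + left-handed substrate -> free catalyst + left-handed product; partner + free catalyst + right-handed substrate -> free catalyst + right-handed product; left-handed substrate + racemization catalyst <-> right-handed substrate + racemization catalyst; partner + racemization catalyst -> spent catalyst
- the reaction counts as stopped when no species that holds the left-handed substrate and right-handed substrate together changes by six tenths of a point or more over the second half of the time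

- The two substrates together, 1.00 mM, are the limiting reagent against 1.50 mM of partner. Partner charged less both substrates charged is 0.500 mM, the partner surplus. The racemization catalyst can take no more partner than its own 0.31 µM, so Monday's flask holds enough partner for both substrates as charged.
- Bound from below: left-handed product leads at Monday's first reading, 46.4% against 33.0%. Left-handed substrate therefore falls faster, and any net racemization runs from right-handed to left-handed substrate, so Monday's flask, once finished, holds at least 50.0% of left-handed product.
- Bound from above: right-handed product does not fall, so Monday's 48.5% at 15.0 min leaves room for 51.5% of left-handed product, give or take 1 percentage point.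
- The forecast gives 51.6% (50.9% to 52.4%) of left-handed product and 48.4% of right-handed product, names as the end "all of the left-handed substrate has reacted", and holds that “racemization moves little material and probably dies early”. Its left-handed value stands 0.1 points from the upper bound, inside the scatter.
- The flask gives 50.9% of left-handed product and 49.1% of right-handed product, and its end is "all of the left-handed substrate has reacted". This left-handed value lies inside the bracket, and the forecast held.

    partner + free catalyst + left-handed substrate → free catalyst + left-handed product (k = 4.20 × 10⁷ L² mol⁻² s⁻¹)
    partner + free catalyst + right-handed substrate → free catalyst + right-handed product (k = 1.85 × 10⁷ L² mol⁻² s⁻¹)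
    left-handed substrate + racemization catalyst ⇌ right-handed substrate + racemization catalyst, rate k3*[racemization catalyst]*[left-handed substrate] forward; the back reaction follows from the equilibrium constant (k = 46100 L mol⁻¹ s⁻¹)
    partner + racemization catalyst → spent catalyst (k = 64.8 L mol⁻¹ s⁻¹)

- Partner's half-life is 9.6 h by the step into spent catalyst alone and 1.3 min by the left-handed step alone, each with the other concentrations held at charge. The flask keeps 33% of its partner at 40.0 min, and the surplus as a share of the charge is 33.3%. The neighbour with 0.60 mM of partner has a surplus of −0.400 mM; it keeps 0% of its partner, and its left-handed and right-handed substrates stand at 16.7% and 23.3% of the two charged, together 40.0% against a shortfall of 40.0%.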